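**Strategy.** The dimer is cut at the C4–C8 interflavan bond into two copies of one protected 2,3-cis flavan-3-ol, and that monomer is cut at O1–C8a of ring C. Ring A is a phloroglucinol: its oxygens on C8a, C5 and C7 are mutually meta around C4a, so a 2,4,6-trifluorophenyl group stands in for it. In the key step the C2 alkoxide of an open-chain (1R,2R)-carbinol, whose stereocenters descend from one purchased glycidate center through chelation control, displaces either of two equivalent ortho fluorines (C2 retained), and benzyloxide replaces the other two in the same flask. DDQ activation and biomimetic Friedel–Crafts union of two monomers then set C4.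

Key step: step 5

Remark on the chemistry: flavan numbering is used throughout (O1, C2, C3, C4, C4a, C5–C8, C8a); the target is read as the 2,3-cis-3,4-trans (4β→8) dimer with all five stereocenters R.

Step 1
Reactants: 1 2-bromo-1,3,5-trifluorobenzene; 2 methyl (2R)-oxirane-2-carboxylate
Product: 4 methyl (2R)-2-hydroxy-3-(2,4,6-trifluorophenyl)propanoate, via arylmagnesium chloride 3 (not isolated)
Conditions: iPrMgCl, THF, −20 °C; then CuI (10 mol%), 2, −40 → −20 °C; aq. NH4Cl
Reagents that add atoms: none
Why: Bromine–magnesium exchange followed by copper-catalysed SN2 opening of the epoxide at its unsubstituted CH2 terminus, which at low temperature should outrun addition to the ester; the purchased stereocenter is not touched and becomes C3.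

Step 2
Reactants: 4 methyl (2R)-2-hydroxy-3-(2,4,6-trifluorophenyl)propanoate
Product: 5 methyl (2R)-2-(benzyloxy)-3-(2,4,6-trifluorophenyl)propanoate
Conditions: BnOC(=NH)CCl3, TfOH (cat.), CH2Cl2–cyclohexane, 0 °C → rt
Reagents that add atoms: benzyl 2,2,2-trichloroacetimidate, ClC(Cl)(Cl)C(=N)OCc1ccccc1
Why: Acid-catalysed O-benzylation with a trichloroacetimidate needs no base, so the α-stereocenter is not epimerised and no alkoxide is exposed to the fluoroarene, and the electron-poor ring does not capture the benzyl cation.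

Step 3
Reactants: 5 methyl (2R)-2-(benzyloxy)-3-(2,4,6-trifluorophenyl)propanoate
Product: 6 (2R)-2-(benzyloxy)-3-(2,4,6-trifluorophenyl)propanal
Conditions: iBu2AlH (DIBAL-H, 1.1 equiv), toluene, −78 °C; MeOH, then aq. KNaC4H4O6 (potassium sodium tartrate); used crude
Reagents that add atoms: none
Why: Partial ester reduction by DIBAL-H stops at the aluminium hemiacetal at −78 °C and releases the aldehyde on work-up; using it crude avoids epimerisation of the α-benzyloxy center.

Step 4
Reactants: 6 (2R)-2-(benzyloxy)-3-(2,4,6-trifluorophenyl)propanal; 7 phenylmagnesium bromide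
Product: 8 (1R,2R)-2-(benzyloxy)-1-phenyl-3-(2,4,6-trifluorophenyl)propan-1-ol
Conditions: MgBr2·OEt2, CH2Cl2, −78 °C; then 7 (in Et2O), −78 °C; aq. NH4Cl
Reagents that add atoms: none
Why: Cram-chelate-controlled Grignard addition: magnesium bridges the aldehyde and benzyloxy oxygens and phenyl should enter the Re face past the small α-hydrogen, setting C1 as R (syn to the benzyloxy group); any anti epimer is removed by chromatography.

Step 5
Reactants: 8 (1R,2R)-2-(benzyloxy)-1-phenyl-3-(2,4,6-trifluorophenyl)propan-1-ol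
Product: 11 (2R,3R)-3,5,7-tris(benzyloxy)-2-phenylchromane, via difluoroflavan 9 (not isolated), via monofluoroflavan 10 (not isolated)
Conditions: KH (1.1 equiv), DMPU, 0 → 40 °C; then BnOK (from BnOH and KH, 4 equiv) in DMPU, 110 °C
Reagents that add atoms: benzyl alcohol, OCc1ccccc1
Why: The potassium alkoxide on the carbinol carbon adds to an ortho C–F carbon of the 2,4,6-trifluorophenyl ring and fluoride leaves (SNAr through a Meisenheimer complex), which forges O1–C8a and closes ring C in a 6-exo mode; the closest known reaction type is the intramolecular alkoxide–fluoroarene SNAr used to build chromans and flavans. No stereocenter is created: the carbinol C–O bond is never broken, so C2 and C3 are retained and the syn carbinol should give the 2,3-cis flavan directly. The two ortho fluorines are interchanged by rotation about the C4–C4a bond, so there is no regiochemical choice, and O3 is benzylated, so a five-membered closure is excluded. Benzyloxide then replaces the C7 and C5 fluorines by two intermolecular SNAr steps; as both must go, their order does not matter. The selectivity needed is ring closure before any intermolecular attack at an ortho fluorine, secured by closing the ring at low temperature before benzyloxide is added.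

Step 6
Reactants: 11 (2R,3R)-3,5,7-tris(benzyloxy)-2-phenylchromane
Product: 12 (2R,3R,4S)-3,5,7-tris(benzyloxy)-4-(2-ethoxyethoxy)-2-phenylchromane
Conditions: DDQ (1.5 equiv), 2-ethoxyethanol (5 equiv), CH2Cl2, rt
Reagents that add atoms: 2-ethoxyethanol, CCOCCO
Why: Oxidative benzylic etherification: DDQ abstracts hydride from C4, the C–H benzylic to the electron-rich ring A, and the alcohol should trap the cation on the face anti to the 3-benzyloxy and 2-phenyl groups; the C4 configuration is erased again in step 7.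

Step 7
Reactants: 12 (2R,3R,4S)-3,5,7-tris(benzyloxy)-4-(2-ethoxyethoxy)-2-phenylchromane; 11 (2R,3R)-3,5,7-tris(benzyloxy)-2-phenylchromane (3 equiv, the excess to be recovered)
Product: 13 (2R,3R,4R)-3,5,7-tris(benzyloxy)-2-phenyl-4-[(2R,3R)-3,5,7-tris(benzyloxy)-2-phenylchroman-8-yl]chromane
Conditions: TMSOTf (0.1 equiv), CH2Cl2, −78 → −40 °C; then Et3N
Reagents that add atoms: none
Why: Lewis-acid-mediated Friedel–Crafts arylation that copies proanthocyanidin biosynthesis: TMSOTf ionises the C4 ether to the ring A stabilised benzylic cation, C8 of 11 (less hindered than C6, which lies between two benzyloxy groups) should attack the face anti to the 3-benzyloxy and 2-phenyl groups to set C4 as R (3,4-trans), and the excess of 11 suppresses further chain growth.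

Step 8
Reactants: 13 (2R,3R,4R)-3,5,7-tris(benzyloxy)-2-phenyl-4-[(2R,3R)-3,5,7-tris(benzyloxy)-2-phenylchroman-8-yl]chromane
Product: 14 (2R,3R,4R)-2-phenyl-4-[(2R,3R)-3,5,7-trihydroxy-2-phenylchroman-8-yl]chromane-3,5,7-triol
Conditions: H2 (1 atm), Pd(OH)2/C, THF–MeOH–H2O, rt
Reagents that add atoms: none
Why: Hydrogenolysis of the six O-benzyl groups under neutral conditions, which should leave the acid-labile interflavan bond, the ring C ethers and all five stereocenters untouched.

**Compound list**

1 | 2-bromo-1,3,5-trifluorobenzene | Fc1cc(F)c(Br)c(F)c1 | starting material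
2 | methyl (2R)-oxirane-2-carboxylate (methyl (R)-glycidate) | COC(=O)[C@H]1CO1 | starting material
3 | (2,4,6-trifluorophenyl)magnesium chloride | Cl[Mg]c1c(F)cc(F)cc1F | intermediate
4 | methyl (2R)-2-hydroxy-3-(2,4,6-trifluorophenyl)propanoate | COC(=O)[C@H](O)Cc1c(F)cc(F)cc1F | intermediate
5 | methyl (2R)-2-(benzyloxy)-3-(2,4,6-trifluorophenyl)propanoate | COC(=O)[C@H](OCc1ccccc1)Cc1c(F)cc(F)cc1F | intermediate
6 | (2R)-2-(benzyloxy)-3-(2,4,6-trifluorophenyl)propanal | O=C[C@H](OCc1ccccc1)Cc1c(F)cc(F)cc1F | intermediate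
7 | phenylmagnesium bromide | Br[Mg]c1ccccc1 | starting material
8 | (1R,2R)-2-(benzyloxy)-1-phenyl-3-(2,4,6-trifluorophenyl)propan-1-ol (syn) | O[C@H](c1ccccc1)[C@H](OCc1ccccc1)Cc1c(F)cc(F)cc1F | intermediate
9 | (2R,3R)-3-(benzyloxy)-5,7-difluoro-2-phenylchromane (2,3-cis) | Fc1cc(F)c2c(c1)O[C@H](c1ccccc1)[C@H](OCc1ccccc1)C2 | intermediate
10 | (2R,3R)-3,7-bis(benzyloxy)-5-fluoro-2-phenylchromane (first exchange expected at the less hindered C7) | Fc1cc(OCc3ccccc3)cc2O[C@H](c3ccccc3)[C@H](OCc3ccccc3)Cc12 | intermediate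
11 | (2R,3R)-3,5,7-tris(benzyloxy)-2-phenylchromane (2,3-cis) | O(Cc1ccccc1)c1cc(OCc2ccccc2)c2c(c1)O[C@H](c1ccccc1)[C@H](OCc1ccccc1)C2 | intermediate
12 | (2R,3R,4S)-3,5,7-tris(benzyloxy)-4-(2-ethoxyethoxy)-2-phenylchromane (4-alkoxy trans to 3-benzyloxy) | O(Cc1ccccc1)c1cc(OCc2ccccc2)c2c(c1)O[C@H](c1ccccc1)[C@H](OCc1ccccc1)[C@H]2OCCOCC | intermediate
13 | (2R,3R,4R)-3,5,7-tris(benzyloxy)-2-phenyl-4-[(2R,3R)-3,5,7-tris(benzyloxy)-2-phenylchroman-8-yl]chromane | O(Cc1ccccc1)c1cc(OCc3ccccc3)c2c(c1)O[C@H](c1ccccc1)[C@H](OCc1ccccc1)[C@H]2c1c(OCc3ccccc3)cc(OCc3ccccc3)c2c1O[C@H](c1ccccc1)[C@H](OCc1ccccc1)C2 | intermediate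
14 | (2R,3R,4R)-2-phenyl-4-[(2R,3R)-3,5,7-trihydroxy-2-phenylchroman-8-yl]chromane-3,5,7-triol | Oc1cc(O)c2c(c1)O[C@H](c1ccccc1)[C@H](O)[C@H]2c1c(O)cc(O)c2c1O[C@H](c1ccccc1)[C@H](O)C2 | target

**Totals.** Total steps: 8. Longest linear sequence: 8 steps (1 → 14; compound 11 enters step 7 a second time as the lower unit).

**Steps most likely to fail**

Step 5. The last fluoride–benzyloxide exchange takes place on a ring that already carries two alkoxy groups and may stall, and at the temperature it needs benzyloxide may start to cleave aryl benzyl ethers. The fallback installs both benzyloxy groups before the chain is built, so that only the intramolecular SNAr remains. It sets out from 2. Commercial 1,3,5-trifluorobenzene and BnONa (2 equiv, from BnOH and NaH, NMP, 60 °C) should give 1,3-bis(benzyloxy)-5-fluorobenzene F1. n-BuLi (THF, −78 °C) should metalate F1 at the most acidic position, between fluorine and a benzyloxy group, to give [2,4-bis(benzyloxy)-6-fluorophenyl]lithium F2, which MgBr2·OEt2 converts to [2,4-bis(benzyloxy)-6-fluorophenyl]magnesium bromide F3. CuI-catalysed opening of 2 then gives methyl (2R)-3-[2,4-bis(benzyloxy)-6-fluorophenyl]-2-hydroxypropanoate F4. Benzylation with BnBr and Ag2O (neutral, because this ring is electron-rich) gives methyl (2R)-2-(benzyloxy)-3-[2,4-bis(benzyloxy)-6-fluorophenyl]propanoate F5, DIBAL-H at −78 °C gives (2R)-2-(benzyloxy)-3-[2,4-bis(benzyloxy)-6-fluorophenyl]propanal F6, and chelation-controlled addition of 7 gives (1R,2R)-2-(benzyloxy)-3-[2,4-bis(benzyloxy)-6-fluorophenyl]-1-phenylpropan-1-ol F7. KH in DMPU (rt → 60 °C) closes O1–C8a and the fallback comes back to the route at 11.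

Step 7. The dimer or the electrophile itself may react further at a free C8, so that chain growth beyond the dimer and self-condensation compete. The fallback caps C8 of the electrophilic unit with bromine and sets out from 11. NBS (1 equiv, CH2Cl2, −78 → 0 °C) should brominate C8 selectively to give (2R,3R)-3,5,7-tris(benzyloxy)-8-bromo-2-phenylchromane F8. DDQ and 2-ethoxyethanol give (2R,3R,4S)-3,5,7-tris(benzyloxy)-8-bromo-4-(2-ethoxyethoxy)-2-phenylchromane F9. TMSOTf-mediated union of F9 with 11 (1.5 equiv) gives (2R,3R,4S)-3,5,7-tris(benzyloxy)-8-bromo-2-phenyl-4-[(2R,3R)-3,5,7-tris(benzyloxy)-2-phenylchroman-8-yl]chromane F10, whose upper unit can no longer act as a nucleophile at C8. Hydrogenolysis over Pd(OH)2/C with Et3N removes the bromine together with the six benzyl groups and comes back to the route at 14.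

Step 4. Incomplete chelation would give poor facial selectivity at the aldehyde. The fallback replaces substrate control by reagent control and sets out from 8 obtained as a mixture of C1 epimers. Dess–Martin periodinane (CH2Cl2, rt) converges both epimers on (2R)-2-(benzyloxy)-1-phenyl-3-(2,4,6-trifluorophenyl)propan-1-one F11. Corey–Bakshi–Shibata reduction with (R)-2-methyl-CBS-oxazaborolidine and BH3·SMe2 (phenyl taken as the larger carbonyl substituent, hydride to the Si face) should then deliver the 1R carbinol and come back to the route at 8.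

**Further compounds**

F1 | step 5 | 1,3-bis(benzyloxy)-5-fluorobenzene | Fc1cc(OCc2ccccc2)cc(OCc2ccccc2)c1
F2 | step 5 | [2,4-bis(benzyloxy)-6-fluorophenyl]lithium | [Li]c1c(F)cc(OCc2ccccc2)cc1OCc1ccccc1
F3 | step 5 | [2,4-bis(benzyloxy)-6-fluorophenyl]magnesium bromide | Br[Mg]c1c(F)cc(OCc2ccccc2)cc1OCc1ccccc1
F4 | step 5 | methyl (2R)-3-[2,4-bis(benzyloxy)-6-fluorophenyl]-2-hydroxypropanoate | COC(=O)[C@H](O)Cc1c(F)cc(OCc2ccccc2)cc1OCc1ccccc1
F5 | step 5 | methyl (2R)-2-(benzyloxy)-3-[2,4-bis(benzyloxy)-6-fluorophenyl]propanoate | COC(=O)[C@H](OCc1ccccc1)Cc1c(F)cc(OCc2ccccc2)cc1OCc1ccccc1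
F6 | step 5 | (2R)-2-(benzyloxy)-3-[2,4-bis(benzyloxy)-6-fluorophenyl]propanal | O=C[C@H](OCc1ccccc1)Cc1c(F)cc(OCc2ccccc2)cc1OCc1ccccc1
F7 | step 5 | (1R,2R)-2-(benzyloxy)-3-[2,4-bis(benzyloxy)-6-fluorophenyl]-1-phenylpropan-1-ol | O[C@H](c1ccccc1)[C@H](OCc1ccccc1)Cc1c(F)cc(OCc2ccccc2)cc1OCc1ccccc1
F8 | step 7 | (2R,3R)-3,5,7-tris(benzyloxy)-8-bromo-2-phenylchromane | O(Cc1ccccc1)c1cc(OCc2ccccc2)c2c(c1Br)O[C@H](c1ccccc1)[C@H](OCc1ccccc1)C2
F9 | step 7 | (2R,3R,4S)-3,5,7-tris(benzyloxy)-8-bromo-4-(2-ethoxyethoxy)-2-phenylchromane | O(Cc1ccccc1)c1cc(OCc2ccccc2)c2c(c1Br)O[C@H](c1ccccc1)[C@H](OCc1ccccc1)[C@H]2OCCOCC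
F10 | step 7 | (2R,3R,4S)-3,5,7-tris(benzyloxy)-8-bromo-2-phenyl-4-[(2R,3R)-3,5,7-tris(benzyloxy)-2-phenylchroman-8-yl]chromane | O(Cc1ccccc1)c1cc(OCc3ccccc3)c2c(c1Br)O[C@H](c1ccccc1)[C@H](OCc1ccccc1)[C@H]2c1c(OCc3ccccc3)cc(OCc3ccccc3)c2c1O[C@H](c1ccccc1)[C@H](OCc1ccccc1)C2
F11 | step 4 | (2R)-2-(benzyloxy)-1-phenyl-3-(2,4,6-trifluorophenyl)propan-1-one | O=C(c1ccccc1)[C@H](OCc1ccccc1)Cc1c(F)cc(F)cc1F
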